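## Structural features

The target is a spiro[5.5]undecane of the chamigrene type, numbered here as ring A = C1–C6 and ring B = C6–C11. Ring A carries an exocyclic methylene on C1, the acetate on C3, a secondary bromide on C4 and a gem-dimethyl group on C5; ring B carries a methyl group and a tertiary bromide on C9 and a secondary chloride on C10. The rings share only the quaternary stereocentre C6, which sits between the quaternary C5, the sp2 carbon C1 and two methylene groups (C7, C11). Two pairs of adjacent stereocentres flank it: C3/C4 (acetate and bromine cis) and C9/C10 (bromine and chlorine trans). In the ring B chair that keeps the C5 branch equatorial, both halogens are axial and the chlorine is syn to the axial C1 branch. The fragile groups are the exocyclic alkene (migration into the ring, addition of HX), the tertiary bromide (ionisation, elimination) and the vicinal bromochloride and β-bromo acetate (base-induced elimination, halonium shifts). The real difficulty is threefold: C6 must be set absolutely between two fully substituted carbons and must relate two remote stereo-arrays; the heavier halogen of ring B sits on the more substituted carbon, opposite to what simple BrCl addition to a C9=C10 alkene would be expected to favour; and C4 lies next to CMe2, where no substitution is possible and where a C3 ketone would enolise towards C2 instead. The key step exploits the fact that C1 is an sp2 carbon bonded directly to C6: a vinylpalladium centred on C1 can add across a C6=C11 double bond of a preformed ring B, closing ring A, while an allylic oxygen on C10 chooses the face and ends up as the C10 carbonyl handle.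

## Logic of the disconnections

**29 to 28 to 27.** The O–acyl bond at C3 is cut first, then the O–H bond is returned to silicon. The ester goes on last because it would not survive the amide base used on ring B. The cost is two steps; the gain is that no base-labile group is carried. The forward steps must desilylate and acylate without ionising the C9–Br bond or moving the C1 methylene.

**27 to 24.** The C10–Cl bond is exchanged for a C10–O bond of the same configuration. A direct backside displacement at C10 is not credible: the trajectory runs over ring B beside the axial C1 branch, and C9 is fully substituted. An axial hydroxyl antiperiplanar to the axial C9 bromine lets the bromine perform the first inversion and chloride the second. The gain is that one halogen becomes an oxygen derived from a carbonyl group. The demand is that chloride reopens the bromonium ion at C10 and not at C9.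

**24 to 23.** The C10–H bond is cut to give the C10 carbonyl group. This removes a stereocentre and leaves a ketone flanked by the C9 bromide. The forward step must deliver hydride on the equatorial trajectory, away from the axial C1 branch, and must not let the trans-diaxial alkoxide close to an epoxide.

**23 to 21 to 19.** The C9–Br bond and then the C9–CH3 bond are cut, both being enolate bonds of the C10 ketone. This strips ring B down to an unsubstituted cyclohexanone. The forward steps need enolisation towards C9 (C11 is neopentyl) and entry of bromine on the face anti to C1, which the preferred half-chair should provide.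

**19 to 18.** The carbonyl group is traced to the O–Si bond of an enol ether, the direct product of the ring closure. Nothing is simplified, but the carbonyl position is fixed at C10. The forward cleavage must spare the second silyl ether.

**18 to 15.** The C1–C6 bond is cut. This opens ring A, removes the quaternary stereocentre and leaves a cyclohexene carrying an acyclic chain that ends in a vinyl bromide. The forward step must add C1 and palladium across C6=C11 on the face anti to the C10 silyloxy group and must eliminate only towards C10.

**15 to 14 to 11 and 12.** After the O–Si bond at C3, the C2–C3 bond is cut between an aldehyde carbon and a 2-bromoallyl unit. This separates a three-carbon piece and leaves one stereocentre (C4) to control the next (C3). The forward addition must give the anti bromohydrin and must not enolise the α-bromo aldehyde.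

**11 to 10.** The C4–Br bond is cut at the aldehyde stage. Here C4 is the only enolisable carbon, so the regiochemistry is unambiguous, and C5 is quaternary, so the product cannot lose HBr. A variant of 15 with a ketal at C3 and hydrogen at C4 was considered and set aside: it postpones the bromination to a C3 ketone of ring A, which would enolise towards C2 (α to the carbonyl and allylic to the C1 methylene) and not towards C4. The demand on the forward step is catalyst control of the C4 configuration.

**10 to 9 to 7.** The aldehyde is traced through the primary alcohol to a terminal alkene (C3–O bond). The gain is a robust vinyl group as a masked aldehyde. The demand is hydroboration of the monosubstituted alkene only.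

**7 to 6 to 5.** After the O–Si bond, the C10–H bond is cut to give an achiral enone. All chirality of the route then stems from one catalytic reduction, which must be highly enantioselective.

**5 to 1 and 2.** The C5–C6 bond is cut between the tertiary carbon of a prenyl unit and the carbonyl carbon of a vinylogous ester. Both pieces are commercial. The forward step needs the allylic metal to react through its γ carbon.

## Other disconnections considered

**Alternative 1:** The cut is at C6–C7, with the C9–C12 bond (C12 = the methylene carbon on C1) restored in the reverse direction. This leads from the spiro ketone A1 to the fused octalin carbinol A2, in which ring A is fused through a C1=C6 alkene to a ring made of C1, C12, C9, C10, C11 and C6, and C9 carries a vinyl group and the hydroxyl.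
- Forward step: the potassium alkoxide of A2 (KH, 18-crown-6) undergoes an anionic oxy-Cope shift; C7 bonds to C6 as C9–C12 breaks, which opens the fused ring, closes ring B and leaves the C1 methylene and the C9 enolate.
- In its favour: it needs no metal catalyst, the geometry allows bonding on only one face so the C9 configuration is copied to C6, and the methylene group arises in the same event.
- Better than the chosen plan on one point: oxygen ends up on both C9 and C10, so the C9 methyl could come from a carbonyl addition and no enolate alkylation is needed.
- Against it: A2 is about as complex as the target, with two adjacent stereocentres and a tetrasubstituted ring-fusion alkene to be made in enantiopure form. The new bond forms at a fully substituted alkene carbon next to CMe2 through a bridged, boat-like transition state. The strongly basic conditions exclude a bromide at C4, so ring A keeps a C3 ketal and the C2-versus-C4 enolisation problem returns. The tertiary C9 oxygen must later become the bromide with stereocontrol.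
- Comparison: on structure the two plans are equal in principle, since both add an sp2 carbon to a tetrasubstituted position and both use up a ring B carbinol as the relay. On mechanism the pericyclic step avoids the β-elimination choices of an organopalladium but tolerates fewer functional groups. On step economy the chosen plan should be shorter, because 15 is reached in eight steps from simple materials.

**Alternative 2:** The cut is at C9–C10, which opens the cis-diol A3 to the keto aldehyde A4.
- Forward step: SmI2 reduces the aldehyde to a ketyl, which adds to the methyl ketone; the samarium bridge between the two oxygens gives the cis-diol.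
- In its favour: one mild step closes ring B and sets both oxygenated centres.
- Better than the chosen plan on one point: the C9 methyl arrives with the ketone.
- Against it: the step does not create C6. A4 already needs the quaternary stereocentre, bearing two nearly equal chains next to CMe2, in enantiopure form, and the facial sense of the pinacol closure relative to C6 rests on a small difference between the C1 and C5 branches. A cis-diol maps poorly onto a trans-dihalide: the tertiary C9–O bond must become C–Br with retention and the C10–O bond C–Cl with inversion, the latter over the hindered ring face. Ring A of A3 has a ketone at C1 and no oxygen at C3, so a methylenation next to the quaternary centre and the whole C3/C4 array remain to be built.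
- Comparison: on structure this plan solves the easier problem (ring B oxygenation) and leaves the harder one (C6) open, whereas the chosen plan does the reverse. On mechanism the ketyl addition is reliable and is the equal of the Heck step. On step economy it is likely to be clearly longer.

**Alternative 3:** The cuts are at C9–C10 and C7–C8, which open the enone A5 to the spiro cyclobutanone A6 and 1-(trimethylsilyl)propyne A7.
- Forward step: zerovalent nickel (from Ni(cod)2) with a chiral phosphine couples the carbonyl carbon C10 with the methyl-bearing alkyne carbon. β-Carbon elimination then cleaves C10–C7, and reductive elimination joins C7 to C8.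
- In its favour: it is convergent and redox-neutral.
- Equal or better on one point: C6 becomes stereogenic by catalytic desymmetrisation, so no relay centre has to be built and then destroyed.
- Better on another point: the C9 methyl and the C10 carbonyl are delivered together, so the methylation step of the chosen route would not be needed. A conjugate reduction of A5 would also give a regiodefined C9 enolate for bromination.
- Against it: the two enantiotopic ring bonds of A6 differ only through the C1 and C5 branches on the remote quaternary carbon, which is a demanding recognition task for a ligand. The cyclobutanone is flanked by two fully substituted positions and may be slow to react. The silyl group and the C8=C9 unsaturation must be removed afterwards. A6 itself needs a cyclobutanone annulation onto one exocyclic alkene in the presence of another. Ring A again carries a C3 ketal and inherits the C4 bromination problem.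
- Comparison: on structure the chosen plan is ahead, because the element that controls C6 is an adjacent oxygen substituent and not a remote difference between two branches. On mechanism the alternative is more elegant, but facial control is less assured. On step economy the ring B end-game would be shorter by about one step, and the preparation of A6 would be longer.

Key step: step 9

Remark 1: all spiro compounds are numbered as above (ring A C1–C5, spiro C6, ring B C7–C11), also where this is not the lowest-locant numbering; TBS = tert-butyldimethylsilyl.
Remark 2: the sense of induction in steps 2 and 6 is assigned from the usual models (large-group rule for the oxazaborolidine, phenyl shielding of the enamine); if either proved opposite, the mirror-image catalyst would be used.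
Remark 3: a face-by-face check shows that an (S) carbinol at C10 combined with carbopalladation anti to its silyloxy group gives the (6R) spiro centre of the target.

Step 1
Reactants: 1 prenyl chloride (1-chloro-3-methylbut-2-ene); 2 3-ethoxycyclohex-2-en-1-one
Product: 5 3-(2-methylbut-3-en-2-yl)cyclohex-2-en-1-one, via prenylmagnesium chloride 3 (not isolated), via tertiary carbinol 4 (not isolated)
Conditions: Mg, THF, 0 °C; then 2, −78 → 0 °C; then 1 M HCl, 25 °C
Reagents that add atoms: water, O
Why: The allylic Grignard reagent 3 adds to the carbonyl group of 2 through its γ (tertiary) carbon in a cyclic SE2' transition state to give 4; aqueous acid then hydrolyses the enol ether and dehydrates the β-hydroxy ketone (Stork–Danheiser transposition) to the enone. No stereocentre is formed.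

Step 2
Reactants: 5 3-(2-methylbut-3-en-2-yl)cyclohex-2-en-1-one
Product: 6 (1S)-3-(2-methylbut-3-en-2-yl)cyclohex-2-en-1-ol
Conditions: (R)-Me-CBS oxazaborolidine [(3aR)-1-methyl-3,3-diphenyltetrahydro-1H,3H-pyrrolo[1,2-c][1,3,2]oxazaborole] (0.2 equiv), catecholborane, toluene, −78 °C
Reagents that add atoms: none
Why: Corey–Bakshi–Shibata reduction: the ketone binds to the ring boron with the conjugated alkene arm as the large group and hydride is delivered to the Re face, which sets the (S) carbinol (the future C10). Catecholborane at −78 °C should leave the vinyl group untouched.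

Step 3
Reactants: 6 (1S)-3-(2-methylbut-3-en-2-yl)cyclohex-2-en-1-ol
Product: 7 tert-butyl(dimethyl){[(1S)-3-(2-methylbut-3-en-2-yl)cyclohex-2-en-1-yl]oxy}silane
Conditions: tert-butyldimethylsilyl chloride, imidazole, DMF, 25 °C
Reagents that add atoms: tert-butyldimethylsilyl chloride, CC(C)(C)[Si](C)(C)Cl
Why: Standard silylation of a secondary allylic alcohol; the ether should survive the basic, oxidative and organometallic steps up to the cyclisation and supplies the bulk that later directs the palladium.

Step 4
Reactants: 7 tert-butyl(dimethyl){[(1S)-3-(2-methylbut-3-en-2-yl)cyclohex-2-en-1-yl]oxy}silane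
Product: 9 3-[(3S)-3-(tert-butyldimethylsilyloxy)cyclohex-1-en-1-yl]-3-methylbutan-1-ol, via alkylborane 8 (not isolated)
Conditions: 9-BBN, THF, 0 → 25 °C; then NaOH, H2O2, H2O, 0 → 25 °C
Reagents that add atoms: hydrogen peroxide, OO
Why: Anti-Markovnikov hydroboration with 9-BBN selects the monosubstituted alkene over the trisubstituted ring alkene, and alkaline peroxide oxidises the C–B bond of 8. No stereocentre is formed.

Step 5
Reactants: 9 3-[(3S)-3-(tert-butyldimethylsilyloxy)cyclohex-1-en-1-yl]-3-methylbutan-1-ol
Product: 10 3-[(3S)-3-(tert-butyldimethylsilyloxy)cyclohex-1-en-1-yl]-3-methylbutanal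
Conditions: Dess–Martin periodinane, pyridine, CH2Cl2, 0 → 25 °C
Reagents that add atoms: none
Why: Dess–Martin oxidation of a primary alcohol under buffered conditions stops at the aldehyde and should not affect the alkene or the silyl ether.

Step 6
Reactants: 10 3-[(3S)-3-(tert-butyldimethylsilyloxy)cyclohex-1-en-1-yl]-3-methylbutanal
Product: 11 (2R)-2-bromo-3-[(3S)-3-(tert-butyldimethylsilyloxy)cyclohex-1-en-1-yl]-3-methylbutanal
Conditions: (2S,5S)-2,5-diphenylpyrrolidine (0.2 equiv), PhCO2H (0.2 equiv), 4,4-dibromo-2,6-di-tert-butylcyclohexa-2,5-dien-1-one, CH2Cl2–pentane, −40 °C; short silica plug, used at once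
Reagents that add atoms: 4,4-dibromo-2,6-di-tert-butylcyclohexa-2,5-dien-1-one, CC(C)(C)C1=CC(Br)(Br)C=C(C(C)(C)C)C1=O
Why: Organocatalytic enamine α-bromination of an aldehyde: the aldehyde can enolise only towards C4, and the phenyl group of the C2-symmetric pyrrolidine shields one face of the E-enamine, so the quinoid Br+ donor should set (R) at C4 under catalyst control. C5 is quaternary, so the product cannot lose HBr; it is used at once to limit enolisation.

Step 7
Reactants: 11 (2R)-2-bromo-3-[(3S)-3-(tert-butyldimethylsilyloxy)cyclohex-1-en-1-yl]-3-methylbutanal; 12 2,3-dibromopropene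
Product: 14 (4S,5R)-2,5-dibromo-6-[(3S)-3-(tert-butyldimethylsilyloxy)cyclohex-1-en-1-yl]-6-methylhept-1-en-4-ol, via 2-bromoallylindium dibromide 13 (not isolated)
Conditions: In powder, 12, THF, 25 °C; then 11, −40 → 0 °C; aq NH4Cl
Reagents that add atoms: none
Why: Barbier-type addition of the preformed allylindium reagent 13 to the aldehyde; with the C–Br dipole opposed to the carbonyl (Cornforth or polar Felkin–Anh model) the nucleophile passes the hydrogen and not the quaternary C5, which should give the anti bromohydrin, that is (S) at C3. The organoindium reagent is not basic, so neither epimerisation nor epoxide closure is expected.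

Step 8
Reactants: 14 (4S,5R)-2,5-dibromo-6-[(3S)-3-(tert-butyldimethylsilyloxy)cyclohex-1-en-1-yl]-6-methylhept-1-en-4-ol
Product: 15 (4S,5R)-2,5-dibromo-4-(tert-butyldimethylsilyloxy)-6-[(3S)-3-(tert-butyldimethylsilyloxy)cyclohex-1-en-1-yl]-6-methylhept-1-ene
Conditions: tert-butyldimethylsilyl triflate, 2,6-lutidine, CH2Cl2, −78 → 0 °C
Reagents that add atoms: tert-butyldimethylsilyl triflate, CC(C)(C)[Si](C)(C)OS(=O)(=O)C(F)(F)F
Why: Silylation with the triflate and a hindered pyridine base is fast at low temperature and avoids an alkoxide, which would close the anti bromohydrin to an epoxide.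

Step 9
Reactants: 15 (4S,5R)-2,5-dibromo-4-(tert-butyldimethylsilyloxy)-6-[(3S)-3-(tert-butyldimethylsilyloxy)cyclohex-1-en-1-yl]-6-methylhept-1-ene
Product: 18 (3S,4R,6R)-4-bromo-3,10-bis(tert-butyldimethylsilyloxy)-5,5-dimethyl-1-methylidenespiro[5.5]undec-10-ene, via vinylpalladium bromide 16 (not isolated), via alkylpalladium bromide 17 (not isolated)
Conditions: Pd(OAc)2 (0.1 equiv), PPh3 (0.3 equiv), Ag2CO3 (2 equiv), MeCN, 75 °C
Reagents that add atoms: none
Why: Zerovalent palladium, formed in the flask from Pd(OAc)2 and PPh3, inserts into the vinyl C1–Br bond to give 16; the secondary, neopentyl C4–Br bond should be inert to it. After Ag2CO3 has removed bromide, the vinylpalladium adds syn across C6=C11 in a 6-exo-trig closure that forms C1–C6 and ring A and leaves palladium on C11 (17). C6 is the only new stereocentre: insertion should occur on the face of ring B anti to the C10 silyloxy group, so the (10S) carbinol is translated into (6R), the C3 and C4 centres of the tether being spectators. Only this face places palladium syn to the C10 hydrogen, and since C6 is quaternary this is the sole β-hydrogen, so syn β-hydride elimination gives the C10=C11 silyl enol ether regiospecifically and removes the relay centre. An insertion on the other face has no syn β-hydrogen and cannot lead to a diastereomer of 18, which protects the stereochemical purity of the product. The closest known reaction type is the intramolecular Heck cyclisation that builds quaternary spiro centres and terminates towards an oxygen-bearing carbon to give an enol ether. The selectivities needed are exo over 7-endo closure, secured by the four-atom tether between C1 and C6, and no migration of the C1 methylene, secured by the silver salt, which takes up HBr before a palladium hydride can re-add.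

Step 10
Reactants: 18 (3S,4R,6R)-4-bromo-3,10-bis(tert-butyldimethylsilyloxy)-5,5-dimethyl-1-methylidenespiro[5.5]undec-10-ene
Product: 19 (3S,4R,6R)-4-bromo-3-(tert-butyldimethylsilyloxy)-5,5-dimethyl-1-methylidenespiro[5.5]undecan-10-one
Conditions: Bu4NF (1.05 equiv), AcOH, THF, −20 → 0 °C
Reagents that add atoms: none
Why: Fluoride cleaves the O–Si bond of the silyl enol ether much faster than that of the hindered secondary alkyl silyl ether at C3, because an enolate is the leaving group, and acetic acid protonates the enolate at once; this unmasks the C10 ketone.

Step 11
Reactants: 19 (3S,4R,6R)-4-bromo-3-(tert-butyldimethylsilyloxy)-5,5-dimethyl-1-methylidenespiro[5.5]undecan-10-one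
Product: 21 (3S,4R,6R)-4-bromo-3-(tert-butyldimethylsilyloxy)-5,5,9-trimethyl-1-methylidenespiro[5.5]undecan-10-one (C9 epimers), via lithium enolate 20 (not isolated)
Conditions: LiN(iPr)2, THF, −78 °C; then MeI, −78 → −40 °C
Reagents that add atoms: iodomethane, CI
Why: Kinetic deprotonation should occur at C9, because C11 is a neopentyl methylene next to the quaternary C6; C-methylation of enolate 20 gives the 9-methyl ketone. The C9 configuration is of no consequence, since this centre is made planar again in step 12.

Step 12
Reactants: 21 (3S,4R,6R)-4-bromo-3-(tert-butyldimethylsilyloxy)-5,5,9-trimethyl-1-methylidenespiro[5.5]undecan-10-one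
Product: 23 (3S,4R,6R,9S)-4,9-dibromo-3-(tert-butyldimethylsilyloxy)-5,5,9-trimethyl-1-methylidenespiro[5.5]undecan-10-one, via trimethylsilyl enol ether 22 (not isolated)
Conditions: Me3SiCl, NaI, Et3N, MeCN, 25 °C; then N-bromosuccinimide, THF, −78 °C
Reagents that add atoms: N-bromosuccinimide, O=C1CCC(=O)N1Br
Why: Thermodynamic silylation (Me3SiI formed in the flask) should give the tetrasubstituted C9=C10 enol silane 22, the C11 side being both less substituted and neopentyl. Electrophilic α-bromination of the silyl enol ether then occurs by axial attack on the half-chair that keeps the C5 branch pseudo-equatorial, that is on the face anti to C1, which should give the axial tertiary bromide with the methyl group equatorial (9S).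

Step 13
Reactants: 23 (3S,4R,6R,9S)-4,9-dibromo-3-(tert-butyldimethylsilyloxy)-5,5,9-trimethyl-1-methylidenespiro[5.5]undecan-10-one
Product: 24 (3S,4R,6R,9S,10S)-4,9-dibromo-3-(tert-butyldimethylsilyloxy)-5,5,9-trimethyl-1-methylidenespiro[5.5]undecan-10-ol
Conditions: Li[BH(sec-Bu)3], THF, −78 °C; AcOH quench at −78 °C
Reagents that add atoms: none
Why: The bulky borohydride should attack C10 on the equatorial trajectory, from the face opposite the axial C1 branch of C6 (1,3-related), giving the axial (10S) alcohol trans-diaxial to the C9 bromine. The cold acidic quench prevents the alkoxide from closing to an epoxide.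

Step 14
Reactants: 24 (3S,4R,6R,9S,10S)-4,9-dibromo-3-(tert-butyldimethylsilyloxy)-5,5,9-trimethyl-1-methylidenespiro[5.5]undecan-10-ol
Product: 27 tert-butyl{[(3S,4R,6R,9S,10S)-4,9-dibromo-10-chloro-5,5,9-trimethyl-1-methylidenespiro[5.5]undecan-3-yl]oxy}dimethylsilane, via chlorosulfite 25 (not isolated), via bromonium chloride 26 (not isolated)
Conditions: SOCl2, pyridine, CH2Cl2, −20 → 0 °C
Reagents that add atoms: thionyl chloride, O=S(Cl)Cl
Why: Deoxychlorination of a β-bromo alcohol with neighbouring-group participation: chlorosulfite 25 ionises with help from the antiperiplanar axial bromine, and bromonium ion 26 is reopened by chloride at C10 in the trans-diaxial (Fürst–Plattner) sense, on the face from which the leaving group departed. Two inversions give net retention at C10 (10S), and the bromine stays on the tertiary C9.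

Step 15
Reactants: 27 tert-butyl{[(3S,4R,6R,9S,10S)-4,9-dibromo-10-chloro-5,5,9-trimethyl-1-methylidenespiro[5.5]undecan-3-yl]oxy}dimethylsilane
Product: 28 (3S,4R,6R,9S,10S)-4,9-dibromo-10-chloro-5,5,9-trimethyl-1-methylidenespiro[5.5]undecan-3-ol
Conditions: HF·pyridine, pyridine, THF, 0 → 25 °C
Reagents that add atoms: none
Why: Buffered HF·pyridine removes the secondary silyl ether without a base, which could eliminate the tertiary bromide, and without a strong acid, which could add to the exocyclic alkene.

Step 16
Reactants: 28 (3S,4R,6R,9S,10S)-4,9-dibromo-10-chloro-5,5,9-trimethyl-1-methylidenespiro[5.5]undecan-3-ol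
Product: 29 (3S,4R,6R,9S,10S)-4,9-dibromo-10-chloro-5,5,9-trimethyl-1-methylidenespiro[5.5]undecan-3-yl acetate (target)
Conditions: Ac2O, 4-(dimethylamino)pyridine (0.1 equiv), pyridine, CH2Cl2, 25 °C
Reagents that add atoms: acetic anhydride, CC(=O)OC(C)=O
Why: Acylation by nucleophilic catalysis (acylpyridinium) of the secondary alcohol cis to the C4 bromine; a cis bromohydrin cannot close to an epoxide, and the mild base should not eliminate the halides.

## Compound list

1 | prenyl chloride (1-chloro-3-methylbut-2-ene) | CC(C)=CCCl | starting material
2 | 3-ethoxycyclohex-2-en-1-one | CCOC1=CC(=O)CCC1 | starting material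
3 | prenylmagnesium chloride | CC(C)=CC[Mg]Cl | intermediate (not isolated)
4 | 3-ethoxy-1-(2-methylbut-3-en-2-yl)cyclohex-2-en-1-ol (racemic, present as its magnesium alkoxide) | C=CC(C)(C)C1(O)C=C(OCC)CCC1 | intermediate (not isolated)
5 | 3-(2-methylbut-3-en-2-yl)cyclohex-2-en-1-one | C=CC(C)(C)C1=CC(=O)CCC1 | intermediate
6 | (1S)-3-(2-methylbut-3-en-2-yl)cyclohex-2-en-1-ol | C=CC(C)(C)C1=C[C@@H](O)CCC1 | intermediate
7 | tert-butyl(dimethyl){[(1S)-3-(2-methylbut-3-en-2-yl)cyclohex-2-en-1-yl]oxy}silane | C=CC(C)(C)C1=C[C@@H](O[Si](C)(C)C(C)(C)C)CCC1 | intermediate
8 | 9-{3-[(3S)-3-(tert-butyldimethylsilyloxy)cyclohex-1-en-1-yl]-3-methylbutyl}-9-borabicyclo[3.3.1]nonane | CC(C)(CCB1C2CCCC1CCC2)C1=C[C@@H](O[Si](C)(C)C(C)(C)C)CCC1 | intermediate (not isolated)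
9 | 3-[(3S)-3-(tert-butyldimethylsilyloxy)cyclohex-1-en-1-yl]-3-methylbutan-1-ol | CC(C)(CCO)C1=C[C@@H](O[Si](C)(C)C(C)(C)C)CCC1 | intermediate
10 | 3-[(3S)-3-(tert-butyldimethylsilyloxy)cyclohex-1-en-1-yl]-3-methylbutanal | CC(C)(CC=O)C1=C[C@@H](O[Si](C)(C)C(C)(C)C)CCC1 | intermediate
11 | (2R)-2-bromo-3-[(3S)-3-(tert-butyldimethylsilyloxy)cyclohex-1-en-1-yl]-3-methylbutanal | O=C[C@H](Br)C(C)(C)C1=C[C@@H](O[Si](C)(C)C(C)(C)C)CCC1 | intermediate
12 | 2,3-dibromopropene | C=C(Br)CBr | starting material
13 | (2-bromoprop-2-en-1-yl)indium dibromide (simplest formula of the allylindium sesquibromide) | C=C(Br)C[In](Br)Br | intermediate (not isolated)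
14 | (4S,5R)-2,5-dibromo-6-[(3S)-3-(tert-butyldimethylsilyloxy)cyclohex-1-en-1-yl]-6-methylhept-1-en-4-ol | C=C(Br)C[C@H](O)[C@H](Br)C(C)(C)C1=C[C@@H](O[Si](C)(C)C(C)(C)C)CCC1 | intermediate
15 | (4S,5R)-2,5-dibromo-4-(tert-butyldimethylsilyloxy)-6-[(3S)-3-(tert-butyldimethylsilyloxy)cyclohex-1-en-1-yl]-6-methylhept-1-ene | C=C(Br)C[C@H](O[Si](C)(C)C(C)(C)C)[C@H](Br)C(C)(C)C1=C[C@@H](O[Si](C)(C)C(C)(C)C)CCC1 | intermediate (precursor of the key step)
16 | vinylpalladium bromide from insertion of palladium into the C1–Br bond of 15 (phosphine ligands omitted) | C=C([Pd]Br)C[C@H](O[Si](C)(C)C(C)(C)C)[C@H](Br)C(C)(C)C1=C[C@@H](O[Si](C)(C)C(C)(C)C)CCC1 | intermediate (not isolated)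
17 | spirocyclic σ-alkylpalladium bromide, palladium on C11 cis to C1 and to H-10 (phosphine ligands omitted) | C=C1C[C@H](O[Si](C)(C)C(C)(C)C)[C@H](Br)C(C)(C)[C@@]12CCC[C@H](O[Si](C)(C)C(C)(C)C)[C@H]2[Pd]Br | intermediate (not isolated)
18 | (3S,4R,6R)-4-bromo-3,10-bis(tert-butyldimethylsilyloxy)-5,5-dimethyl-1-methylidenespiro[5.5]undec-10-ene | C=C1C[C@H](O[Si](C)(C)C(C)(C)C)[C@H](Br)C(C)(C)[C@@]12CCCC(O[Si](C)(C)C(C)(C)C)=C2 | intermediate (product of the key step)
19 | (3S,4R,6R)-4-bromo-3-(tert-butyldimethylsilyloxy)-5,5-dimethyl-1-methylidenespiro[5.5]undecan-10-one | C=C1C[C@H](O[Si](C)(C)C(C)(C)C)[C@H](Br)C(C)(C)[C@@]12CCCC(=O)C2 | intermediate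
20 | lithium C9=C10 enolate of 19 | C=C1C[C@H](O[Si](C)(C)C(C)(C)C)[C@H](Br)C(C)(C)[C@@]12CCC=C(O[Li])C2 | intermediate (not isolated)
21 | (3S,4R,6R)-4-bromo-3-(tert-butyldimethylsilyloxy)-5,5,9-trimethyl-1-methylidenespiro[5.5]undecan-10-one (C9 epimers) | C=C1C[C@H](O[Si](C)(C)C(C)(C)C)[C@H](Br)C(C)(C)[C@@]12CCC(C)C(=O)C2 | intermediate
22 | C9=C10 trimethylsilyl enol ether of 21 | C=C1C[C@H](O[Si](C)(C)C(C)(C)C)[C@H](Br)C(C)(C)[C@@]12CCC(C)=C(O[Si](C)(C)C)C2 | intermediate (not isolated)
23 | (3S,4R,6R,9S)-4,9-dibromo-3-(tert-butyldimethylsilyloxy)-5,5,9-trimethyl-1-methylidenespiro[5.5]undecan-10-one | C=C1C[C@H](O[Si](C)(C)C(C)(C)C)[C@H](Br)C(C)(C)[C@@]12CC[C@](C)(Br)C(=O)C2 | intermediate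
24 | (3S,4R,6R,9S,10S)-4,9-dibromo-3-(tert-butyldimethylsilyloxy)-5,5,9-trimethyl-1-methylidenespiro[5.5]undecan-10-ol | C=C1C[C@H](O[Si](C)(C)C(C)(C)C)[C@H](Br)C(C)(C)[C@@]12CC[C@](C)(Br)[C@@H](O)C2 | intermediate
25 | C10 chlorosulfite of 24 | C=C1C[C@H](O[Si](C)(C)C(C)(C)C)[C@H](Br)C(C)(C)[C@@]12CC[C@](C)(Br)[C@@H](OS(=O)Cl)C2 | intermediate (not isolated)
26 | C9–C10 bromonium ion on the face anti to C1, chloride counter-ion | C=C1C[C@H](O[Si](C)(C)C(C)(C)C)[C@H](Br)C(C)(C)[C@@]12CC[C@]3(C)[Br+][C@@H]3C2.[Cl-] | intermediate (not isolated)
27 | tert-butyl{[(3S,4R,6R,9S,10S)-4,9-dibromo-10-chloro-5,5,9-trimethyl-1-methylidenespiro[5.5]undecan-3-yl]oxy}dimethylsilane | C=C1C[C@H](O[Si](C)(C)C(C)(C)C)[C@H](Br)C(C)(C)[C@@]12CC[C@](C)(Br)[C@@H](Cl)C2 | intermediate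
28 | (3S,4R,6R,9S,10S)-4,9-dibromo-10-chloro-5,5,9-trimethyl-1-methylidenespiro[5.5]undecan-3-ol | C=C1C[C@H](O)[C@H](Br)C(C)(C)[C@@]12CC[C@](C)(Br)[C@@H](Cl)C2 | intermediate
29 | (3S,4R,6R,9S,10S)-4,9-dibromo-10-chloro-5,5,9-trimethyl-1-methylidenespiro[5.5]undecan-3-yl acetate | C=C1C[C@H](OC(C)=O)[C@H](Br)C(C)(C)[C@@]12CC[C@](C)(Br)[C@@H](Cl)C2 | target

## Step count and least certain steps

Total step count: 16. Longest linear sequence: 16 steps (from 1 and 2; 12 enters at step 7).

**Step 9 (key step).** The most likely failure is slow insertion of the vinylpalladium into the trisubstituted alkene, whose reacting carbon carries the CMe2 group. That would let reduction of the vinyl–palladium bond, insertion syn to the silyloxy group followed by loss of the silyloxy group, or migration of the C1 methylene by a palladium hydride compete. The fallback sets out from 15. Acid methanolysis should remove the allylic silyl ether selectively, the C3 ether being deactivated by the adjacent C–Br bond, to give the allylic alcohol F1. MnO2 oxidation gives the enone F2. A reductive Heck (conjugate) cyclisation with Pd(OAc)2, (R)-BINAP and HCO2Na would then add the vinylpalladium to the electron-poor β-carbon C6, and the palladium enolate would be reduced by formate. This returns to the route at 19. The spiro centre would then depend on the ligand and the C3/C4 centres, not on the carbinol relay.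

**Step 6.** The risk is incomplete facial discrimination on a neopentyl-type enamine, or partial loss of configuration of the α-bromo aldehyde by enolisation before it is used. The fallback sets out from 10 and uses auxiliary control:
- NaClO2 oxidation gives the acid F3.
- Acylation of (4R)-4-benzyl-1,3-oxazolidin-2-one through the pivaloyl mixed anhydride gives the imide F4.
- Bromination of its boron enolate (Bu2BOTf, iPr2NEt, then N-bromosuccinimide) gives the bromo imide F5.
- LiBH4 reduction gives the bromo alcohol F6.
- Dess–Martin oxidation returns to the route at 11.

**Step 7.** The risk is erosion of the anti selectivity if the very large quaternary substituent, and not the C–Br dipole, dictates the reactive conformation, or insertion of indium into the α-C–Br bond. The fallback sets out from 14 as the mixture of C4-carbinol epimers. Dess–Martin oxidation gives the α-bromo ketone F7, and catalyst-controlled reduction with (R)-Me-CBS oxazaborolidine and catecholborane should set the carbinol independently of the substrate bias and return to 14.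

**Step 12.** The risk is entry of bromine on the face syn to C1, because the facial bias at C9 comes only from the conformational preference of the remote spiro centre. The fallback covers the case in which electrophiles prove to enter mainly from that face, and it exchanges the order of the two electrophiles. It sets out from 19: enolate 20 is brominated with N-bromosuccinimide to the 9-bromo ketone F8; re-enolisation with LiN(SiMe3)2 and methylation then brings the methyl group in on that same face and leaves the bromine on the face anti to C1. This returns to the route at 23.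

**Step 13.** The risk is hydride delivery antiperiplanar to the C–Br bond (axial attack, polar Felkin–Anh control), which would give the cis bromohydrin, or closure of the trans-diaxial alkoxide to an epoxide on warming. The fallback sets out from 23 and returns at 24. It replaces substrate control by catalyst control, using (R)-Me-CBS oxazaborolidine with catecholborane; the aluminium- and lithium-free boron alkoxide is also less prone to epoxide closure. No new compound arises.

**Step 14.** The risk is opening of the bromonium ion at the tertiary carbon, a 1,2-bromine shift giving the 9-chloro-10-bromo isomer, or loss of a proton from the chlorosulfite or the bromonium ion. The fallback sets out from 21 and brings the chlorine in by epoxide opening, where attack at the less substituted carbon and trans-diaxial opening coincide: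
- Tf2O with 2,6-di-tert-butyl-4-methylpyridine gives the thermodynamic enol triflate F9.
- Reduction with Pd(OAc)2, PPh3, Bu3N and HCO2H gives the C9=C10 alkene F10.
- Epoxidation with m-chloroperbenzoic acid on the face anti to C1 gives the epoxide F11.
- Opening with LiCl and AcOH at C10 gives the chlorohydrin F12.
- Me3SiBr converts the tertiary alcohol into the bromide through the chloronium ion or tertiary cation, with bromide entering axially anti to chlorine. This returns to the route at 27.

## Further compounds

F1 | step 9 | (1S)-3-[(4S,5R)-2,5-dibromo-4-(tert-butyldimethylsilyloxy)-6-methylhept-1-en-6-yl]cyclohex-2-en-1-ol | C=C(Br)C[C@H](O[Si](C)(C)C(C)(C)C)[C@H](Br)C(C)(C)C1=C[C@@H](O)CCC1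
F2 | step 9 | 3-[(4S,5R)-2,5-dibromo-4-(tert-butyldimethylsilyloxy)-6-methylhept-1-en-6-yl]cyclohex-2-en-1-one | C=C(Br)C[C@H](O[Si](C)(C)C(C)(C)C)[C@H](Br)C(C)(C)C1=CC(=O)CCC1
F3 | step 6 | 3-[(3S)-3-(tert-butyldimethylsilyloxy)cyclohex-1-en-1-yl]-3-methylbutanoic acid | CC(C)(CC(=O)O)C1=C[C@@H](O[Si](C)(C)C(C)(C)C)CCC1
F4 | step 6 | (4R)-4-benzyl-3-{3-[(3S)-3-(tert-butyldimethylsilyloxy)cyclohex-1-en-1-yl]-3-methylbutanoyl}-1,3-oxazolidin-2-one | O=C1OC[C@@H](Cc2ccccc2)N1C(=O)CC(C)(C)C1=C[C@@H](O[Si](C)(C)C(C)(C)C)CCC1
F5 | step 6 | (4R)-4-benzyl-3-{(2R)-2-bromo-3-[(3S)-3-(tert-butyldimethylsilyloxy)cyclohex-1-en-1-yl]-3-methylbutanoyl}-1,3-oxazolidin-2-one | O=C1OC[C@@H](Cc2ccccc2)N1C(=O)[C@H](Br)C(C)(C)C1=C[C@@H](O[Si](C)(C)C(C)(C)C)CCC1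
F6 | step 6 | (2R)-2-bromo-3-[(3S)-3-(tert-butyldimethylsilyloxy)cyclohex-1-en-1-yl]-3-methylbutan-1-ol | OC[C@H](Br)C(C)(C)C1=C[C@@H](O[Si](C)(C)C(C)(C)C)CCC1
F7 | step 7 | (5R)-2,5-dibromo-6-[(3S)-3-(tert-butyldimethylsilyloxy)cyclohex-1-en-1-yl]-6-methylhept-1-en-4-one | C=C(Br)CC(=O)[C@H](Br)C(C)(C)C1=C[C@@H](O[Si](C)(C)C(C)(C)C)CCC1
F8 | step 12 | (3S,4R,6R)-4,9-dibromo-3-(tert-butyldimethylsilyloxy)-5,5-dimethyl-1-methylidenespiro[5.5]undecan-10-one (C9 epimers) | C=C1C[C@H](O[Si](C)(C)C(C)(C)C)[C@H](Br)C(C)(C)[C@@]12CCC(Br)C(=O)C2
F0 | step 13 | none | none
F9 | step 14 | (3S,4R,6R)-4-bromo-3-(tert-butyldimethylsilyloxy)-5,5,9-trimethyl-1-methylidenespiro[5.5]undec-9-en-10-yl trifluoromethanesulfonate | C=C1C[C@H](O[Si](C)(C)C(C)(C)C)[C@H](Br)C(C)(C)[C@@]12CCC(C)=C(OS(=O)(=O)C(F)(F)F)C2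
F10 | step 14 | (3S,4R,6R)-4-bromo-3-(tert-butyldimethylsilyloxy)-5,5,9-trimethyl-1-methylidenespiro[5.5]undec-9-ene | C=C1C[C@H](O[Si](C)(C)C(C)(C)C)[C@H](Br)C(C)(C)[C@@]12CCC(C)=CC2
F11 | step 14 | 9,10-epoxide of F10 on the face anti to C1 | C=C1C[C@H](O[Si](C)(C)C(C)(C)C)[C@H](Br)C(C)(C)[C@@]12CC[C@]3(C)O[C@@H]3C2
F12 | step 14 | (3S,4R,6R,9S,10S)-4-bromo-10-chloro-3-(tert-butyldimethylsilyloxy)-5,5,9-trimethyl-1-methylidenespiro[5.5]undecan-9-ol | C=C1C[C@H](O[Si](C)(C)C(C)(C)C)[C@H](Br)C(C)(C)[C@@]12CC[C@](C)(O)[C@@H](Cl)C2
A1 | alternative 1 | spiro ketone with C9 carbonyl, C10 4-methoxybenzyl ether, C1 methylene and C3 dioxolane (spiro centre as in the target) | C=C1CC2(OCCO2)CC(C)(C)[C@@]13CCC(=O)[C@H](OCc4ccc(OC)cc4)C3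
A2 | alternative 1 | fused octalin carbinol: ring A fused through C1=C6 to a ring C1–C12–C9–C10–C11–C6, tertiary C9 alcohol with vinyl group cis to the C10 4-methoxybenzyl ether, C3 dioxolane | C=C[C@@]1(O)CC2=C(C[C@H]1OCc1ccc(OC)cc1)C(C)(C)CC1(OCCO1)C2
A3 | alternative 2 | spiro cis-diol with tertiary C9 and secondary C10 hydroxyls and a C1 ketone | O=C1CCCC(C)(C)[C@@]12CC[C@](C)(O)[C@H](O)C2
A4 | alternative 2 | keto aldehyde: 3,3-dimethylcyclohexanone with a quaternary C2 bearing 2-oxoethyl and 3-oxobutyl chains | O=C1CCCC(C)(C)[C@@]1(CC=O)CCC(C)=O
A5 | alternative 3 | spiro enone with C10 ketone, C9 methyl, C8 trimethylsilyl, C1 methylene and C3 dioxolane | C=C1CC2(OCCO2)CC(C)(C)[C@@]13CC([Si](C)(C)C)=C(C)C(=O)C3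
A6 | alternative 3 | spiro cyclobutanone: cyclobutanone spiro-fused through its 3-position to ring A (C1 methylene, C3 dioxolane, C5 gem-dimethyl); achiral | C=C1CC2(OCCO2)CC(C)(C)C13CC(=O)C3
A7 | alternative 3 | 1-(trimethylsilyl)propyne | CC#C[Si](C)(C)C
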